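Two questions stood before me: how much substrate each flask had left at the end, and how much of what had become intermediate the second step had already carried away.

| setting | south-west | east | maple | larch | elm |
|---|---|---|---|---|---|
| substrate | 0.19 M | 0.19 M | 0.19 M | 0.19 M | 0.19 M |
| coupling partner | 0.475 M | 0.475 M | 0.475 M | 0.475 M | 0.475 M |
| free catalyst | 0.25 mM | 0.57 mM | 0.38 mM | 0.38 mM | 0.38 mM |
| second catalyst | 9.9 mM | 9.9 mM | 9.9 mM | 9.9 mM | 9.9 mM |
| temperature | −5 °C | 17 °C | 25 °C | 5 °C | −15 °C |
| remark | run made earlier | run made earlier |  |  |  |
| time |  |  | 2.0 min | 2.0 min | 2.0 min |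

south-west run (percent of the substrate charged)

| time / min | intermediate / % | product / % |
|---|---|---|
| 0.667 | 3.7 | 0.8 |
| 1.33 | 7.8 | 0.7 |
| 2.00 | 11.2 | 1.5 |
| 4.00 | 16.3 | 5.2 |
| 6.00 | 20.9 | 9.9 |

east run (percent of the substrate charged)

| time / s | intermediate / % | product / % |
|---|---|---|
| 15.0 | 10.3 | 1.6 |
| 30.0 | 17.9 | 2.8 |
| 40.0 | 22.8 | 3.8 |
| 60.0 | 28.8 | 8.5 |
| 80.0 | 33.1 | 13.6 |

(scatter of a reading: 0.5 percentage points)

- which flask leads in amount of intermediate, in percent of the substrate charged ("all alike" within 1.5 percentage points) (maple / larch / elm / all alike)
- how much intermediate is there at the end, in percent of the substrate charged: maple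
- how much intermediate is there at the end, in percent of the substrate charged: larch
- how much intermediate is there at the end, in percent of the substrate charged: elm

The candidate steps run substrate to intermediate to product, so I took the fraction left as what remained after subtracting both readings. The free catalyst comes back from its step, so I treated the substrate as a pseudo-first-order decay. Its fraction left is e^(−n), where the dose n is the elapsed time divided by the time constant, and n grows in proportion to free catalyst and to time.

The last readings gave n = 0.368 in the south-west run and 0.629 in the east run. Per unit of catalyst and time, the east run was 3.37 times as fast, which set a temperature scale of 4300 K. Scaled to the new flasks, the dose was 0.936 for maple, 0.332 for larch and 0.100 for elm.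

That raised the second question. I read the intermediate's own rate constant from the last interval of each run, as product gained over mean intermediate times interval: 0.126 min⁻¹ in the south-west run and 0.494 min⁻¹ in the east run. Its temperature scale was 4820 K. This gave second doses m of 1.54, 0.483 and 0.126. The intermediate, n/(m−n)·(e^(−n) − e^(−m)), then came to 27.5% in maple, ahead of 22.1% in larch and 8.95% in elm.

The forecast gave 27%, 22.2% and 9.5% for these flasks, slightly apart from my figures, with maple ahead: “Maple leads, since it is the warmest run”.

The flasks gave 28.0% in maple, 22.0% in larch and 9.24% in elm.

    substrate + free catalyst → free catalyst + intermediate (k = 7.40 L mol⁻¹ s⁻¹, Ea = 35.0 kJ mol⁻¹)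
    coupling partner + second catalyst + intermediate → second catalyst + product (k = 0.930 L² mol⁻² s⁻¹, Ea = 39.0 kJ mol⁻¹)
    (constants at 5 °C)

Elm held 9.24% of intermediate partly because it was read at 2.00 min: at 20.0 min, elm held 32.3%. Elm's dose implied 90.5% of the substrate left, and the flask held 90.1%. The neighbour of elm with 1.5 × 10⁻⁴ M of free catalyst has its dose scaled to 0.0396, which implied 96.1% left; that flask held 96.0% substrate and 3.76% intermediate.

The earlier runs and the new flask were generated by integration from invented constants.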